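**Plan**
- Retrosynthesis cuts, in order: the C3–O acyl bond of the ester; the C2–C3 bond of the dihydrofuran ring (O1–C2 becomes an aryl enol ether, the isopropenyl group an allylboronate, C3 an aldehyde); the aryl O–CH2 ether bond; the aryl–acetyl bond at C5; and, in the side chain, the alkene–CO2H bond.
- Enabling feature: C2 carries the ring oxygen O1 and an isopropenyl group and sits next to the C3 carbinol of the five-membered ring, the 1,2-pattern left when a γ-oxyallyl boron unit adds to an aldehyde.
- Forward: the arene is silylated, acetylated and O-alkylated; the aldehyde is parked as the benzylic alcohol; boron is introduced, the allyl ether is isomerised to the Z enol ether and the aldehyde is restored.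
- The dihydrofuran ring, the only ring made, then closes by intramolecular allylboration; acylation at O3 and desilylation of the phenol finish the synthesis.
- Stereochemistry: C3 from the chiral phosphoric acid (aldehyde Re face); C2 from the closed six-membered transition state, which the aryl tether restricts to the cis outcome; enol ether Z from the iridium isomerisation (new methyl trans to oxygen); side-chain Z from (Z)-2-iodobut-2-enal, carried with retention.

Key step: step 8

Assumption: the sense of induction of the (R)-phosphoric acid is taken over from intermolecular allylborations of aryl aldehydes (Re-face attack, which here means 3S); if it proves opposite, the (S)-acid is used.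

Step 1
Reactants: 1 5-bromo-2,4-dihydroxybenzaldehyde
Product: 2 5-bromo-2-hydroxy-4-[(triisopropylsilyl)oxy]benzaldehyde
Conditions: TIPSCl (1.05 equiv), imidazole, DMF, 0 °C
Reagents that add atoms: chlorotri(propan-2-yl)silane, CC(C)[Si](Cl)(C(C)C)C(C)C
Why: Selective phenol silylation, because the 4-hydroxyl is the more acidic and is free, whereas the 2-hydroxyl is held in the hydrogen-bonded chelate with the formyl group.

Step 2
Reactants: 2 5-bromo-2-hydroxy-4-[(triisopropylsilyl)oxy]benzaldehyde; 3 tributyl(1-ethoxyethenyl)stannane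
Product: 5 5-acetyl-2-hydroxy-4-[(triisopropylsilyl)oxy]benzaldehyde, via 1-ethoxyvinyl arene 4 (not isolated)
Conditions: PdCl2(PPh3)2 (5 mol %), toluene, 100 °C; then 1 M HCl, THF, rt
Reagents that add atoms: water, O
Why: Migita–Kosugi–Stille coupling of the aryl bromide with an acetyl-anion equivalent followed by acid hydrolysis of the enol ether, both stages being tolerant of the aldehyde, the chelated phenol and the aryl silyl ether.

Step 3
Reactants: 5 5-acetyl-2-hydroxy-4-[(triisopropylsilyl)oxy]benzaldehyde; 6 3-chloro-2-(chloromethyl)prop-1-ene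
Product: 7 5-acetyl-2-{[2-(chloromethyl)prop-2-en-1-yl]oxy}-4-[(triisopropylsilyl)oxy]benzaldehyde
Conditions: 6 (3 equiv), K2CO3, MeCN, 60 °C
Reagents that add atoms: none
Why: Williamson ether synthesis on the only free phenol, with excess of the symmetrical bis-allylic chloride to suppress double arylation and keep one allylic chloride for borylation.

Step 4
Reactants: 7 5-acetyl-2-{[2-(chloromethyl)prop-2-en-1-yl]oxy}-4-[(triisopropylsilyl)oxy]benzaldehyde
Product: 8 1-[4-{[2-(chloromethyl)prop-2-en-1-yl]oxy}-5-(hydroxymethyl)-2-[(triisopropylsilyl)oxy]phenyl]ethan-1-one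
Conditions: NaBH4 (0.5 equiv), THF/EtOH, −40 °C
Reagents that add atoms: none
Why: Chemoselective borohydride reduction of the aryl aldehyde beside the hindered, donor-deactivated aryl methyl ketone, which stores the aldehyde at the alcohol oxidation level so that no allylboration can take place before the enol ether exists.

Step 5
Reactants: 8 1-[4-{[2-(chloromethyl)prop-2-en-1-yl]oxy}-5-(hydroxymethyl)-2-[(triisopropylsilyl)oxy]phenyl]ethan-1-one; 9 bis(pinacolato)diboron
Product: 10 1-[5-(hydroxymethyl)-4-({2-[(4,4,5,5-tetramethyl-1,3,2-dioxaborolan-2-yl)methyl]prop-2-en-1-yl}oxy)-2-[(triisopropylsilyl)oxy]phenyl]ethan-1-one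
Conditions: Pd2(dba)3 (2.5 mol %), KOAc, THF, 40 °C
Reagents that add atoms: none
Why: Palladium-catalysed borylation of an allylic chloride through a 2-substituted π-allyl intermediate whose two termini are equivalent, with KOAc taking up the chloroborane so that the free alcohol generates no HCl.

Step 6
Reactants: 10 1-[5-(hydroxymethyl)-4-({2-[(4,4,5,5-tetramethyl-1,3,2-dioxaborolan-2-yl)methyl]prop-2-en-1-yl}oxy)-2-[(triisopropylsilyl)oxy]phenyl]ethan-1-one
Product: 11 1-[5-(hydroxymethyl)-4-{[(1Z)-2-methyl-3-(4,4,5,5-tetramethyl-1,3,2-dioxaborolan-2-yl)prop-1-en-1-yl]oxy}-2-[(triisopropylsilyl)oxy]phenyl]ethan-1-one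
Conditions: [Ir(cod)(PMePh2)2]PF6 (3 mol %, activated with H2), THF, rt
Reagents that add atoms: none
Why: Iridium-hydride-catalysed allyl ether to enol ether isomerisation, a 1,3-hydrogen shift from the oxygen-activated OCH2 to the terminal CH2 through a syn-aryloxy π-allyl hydride, which should place the new methyl trans to oxygen (as in E-propenyl ether formation) and so give the Z γ-aryloxyallylboronate.

Step 7
Reactants: 11 1-[5-(hydroxymethyl)-4-{[(1Z)-2-methyl-3-(4,4,5,5-tetramethyl-1,3,2-dioxaborolan-2-yl)prop-1-en-1-yl]oxy}-2-[(triisopropylsilyl)oxy]phenyl]ethan-1-one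
Product: 12 5-acetyl-2-{[(1Z)-2-methyl-3-(4,4,5,5-tetramethyl-1,3,2-dioxaborolan-2-yl)prop-1-en-1-yl]oxy}-4-[(triisopropylsilyl)oxy]benzaldehyde
Conditions: Dess–Martin periodinane, NaHCO3, CH2Cl2, 0 °C; cold work-up, used at once
Reagents that add atoms: none
Why: Dess–Martin oxidation of the benzylic alcohol under buffered, non-acidic conditions that spare the pinacol allylboronate, the enol ether and the silyl ether, the donor-deactivated aldehyde and the weakly nucleophilic boronate being expected to survive brief cold handling without ring closure.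

Step 8
Reactants: 12 5-acetyl-2-{[(1Z)-2-methyl-3-(4,4,5,5-tetramethyl-1,3,2-dioxaborolan-2-yl)prop-1-en-1-yl]oxy}-4-[(triisopropylsilyl)oxy]benzaldehyde
Product: 14 1-[(2S,3S)-3-hydroxy-2-(prop-1-en-2-yl)-6-[(triisopropylsilyl)oxy]-2,3-dihydro-1-benzofuran-5-yl]ethan-1-one, via pinacol borate ester 13 (not isolated)
Conditions: (R)-TRIP phosphoric acid [(R)-3,3'-bis(2,4,6-triisopropylphenyl)-1,1'-binaphthyl-2,2'-diyl hydrogen phosphate] (10 mol %), 4 Å MS, toluene, −30 °C; then aq. NaHCO3
Reagents that add atoms: none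
Why: Proposed new method: the phosphoric acid hydrogen-bonds to a boronate oxygen and to the formyl C–H, boron binds the aldehyde oxygen, and the oxygen-bearing γ-carbon is transferred to the carbonyl carbon through a six-membered chair while the double bond moves outward to become the isopropenyl group; the closest known reactions are the thermal intramolecular allylboration of aldehydes by γ-alkoxyallylboronates and the phosphoric-acid-catalysed intermolecular allylboration of aryl aldehydes with pinacol allylboronates, which have not been combined on a tethered substrate. The dihydrofuran ring closes in the 5-exo-trig mode, C2 attacking the exocyclic C=O. C3 is set by the catalyst, which should expose the Re face of the aldehyde and so give 3S, and C2 is set by the closed transition state, because the short planar aryl tether can only span an axial aryloxy group and an equatorial aryl group, the arrangement that the Z enol ether provides and that leads to the cis (2S,3S) product. The step requires the catalysed pathway to outrun the uncatalysed closure, which is secured by the low reactivity of a pinacol γ-aryloxyallylboronate toward an aldehyde deactivated by ortho and para oxygen donors and by working at −30 °C. Aqueous work-up cleaves borate 13 to alcohol 14.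

Step 9
Reactants: 15 (E)-but-2-enal
Product: 16 (Z)-2-iodobut-2-enal
Conditions: I2, K2CO3, DMAP (20 mol %), THF/H2O, rt
Reagents that add atoms: iodine, II
Why: α-Iodination of an enal by amine conjugate addition, iodination of the resulting enolate and elimination (a Baylis–Hillman-type sequence), which gives the iodide with iodine cis to the methyl group.

Step 10
Reactants: 16 (Z)-2-iodobut-2-enal
Product: 17 (Z)-2-iodobut-2-en-1-ol
Conditions: NaBH4, MeOH, 0 °C
Reagents that add atoms: none
Why: 1,2-Reduction of the enal by borohydride, leaving the vinyl iodide and the alkene geometry untouched.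

Step 11
Reactants: 17 (Z)-2-iodobut-2-en-1-ol
Product: 19 (Z)-2-(hydroxymethyl)but-2-enoic acid, via dilithio alkenyllithium 18 (not isolated)
Conditions: t-BuLi (3.1 equiv), Et2O, −78 °C; CO2; then 1 M HCl
Reagents that add atoms: carbon dioxide, O=C=O
Why: Deprotonation and iodine–lithium exchange give a configurationally stable alkenyllithium whose carboxylation proceeds with retention, placing the carboxyl group cis to the methyl group (Z).

Step 12
Reactants: 19 (Z)-2-(hydroxymethyl)but-2-enoic acid
Product: 21 (Z)-2-(acetoxymethyl)but-2-enoic acid, via mixed acetic anhydride 20 (not isolated)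
Conditions: Ac2O, pyridine, CH2Cl2, 0 °C to rt; then H2O/THF
Reagents that add atoms: acetic anhydride, CC(=O)OC(C)=O
Why: O-Acetylation of the primary allylic alcohol, the mixed anhydride formed at the carboxyl group being hydrolysed on the aqueous quench and no strongly nucleophilic amine being present that could add to the Z alkene.

Step 13
Reactants: 14 1-[(2S,3S)-3-hydroxy-2-(prop-1-en-2-yl)-6-[(triisopropylsilyl)oxy]-2,3-dihydro-1-benzofuran-5-yl]ethan-1-one; 21 (Z)-2-(acetoxymethyl)but-2-enoic acid
Product: 23 (2S,3S)-5-acetyl-2-(prop-1-en-2-yl)-6-[(triisopropylsilyl)oxy]-2,3-dihydro-1-benzofuran-3-yl (2Z)-2-(acetoxymethyl)but-2-enoate, via acid chloride 22 (not isolated)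
Conditions: 21, 1-chloro-N,N,2-trimethylprop-1-en-1-amine, CH2Cl2, 0 °C; added to 14, LiN(SiMe3)2 (1.0 equiv), THF, −78 °C
Reagents that add atoms: none
Why: Acylation of the preformed lithium alkoxide with an acid chloride made under neutral conditions, so that no nucleophilic amine can cause Z to E isomerisation or SN2′ loss of the allylic acetate, and C3 keeps its configuration because its C–O bond is not broken.

Step 14
Reactants: 23 (2S,3S)-5-acetyl-2-(prop-1-en-2-yl)-6-[(triisopropylsilyl)oxy]-2,3-dihydro-1-benzofuran-3-yl (2Z)-2-(acetoxymethyl)but-2-enoate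
Product: 24 (2S,3S)-5-acetyl-6-hydroxy-2-(prop-1-en-2-yl)-2,3-dihydro-1-benzofuran-3-yl (2Z)-2-(acetoxymethyl)but-2-enoate
Conditions: Bu4NF, AcOH (1:1), THF, 0 °C
Reagents that add atoms: none
Why: Fluoride cleavage of the activated aryl silyl ether, buffered with acetic acid so that no phenoxide para to the benzylic ester accumulates and neither ester is touched.

**Compound list**
1 | 5-bromo-2,4-dihydroxybenzaldehyde | O=Cc1cc(Br)c(O)cc1O | starting material
2 | 5-bromo-2-hydroxy-4-[(triisopropylsilyl)oxy]benzaldehyde | O=Cc1cc(Br)c(O[Si](C(C)C)(C(C)C)C(C)C)cc1O | intermediate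
3 | tributyl(1-ethoxyethenyl)stannane | CCCC[Sn](CCCC)(CCCC)C(=C)OCC | starting material
4 | 5-(1-ethoxyethenyl)-2-hydroxy-4-[(triisopropylsilyl)oxy]benzaldehyde | C=C(OCC)c1cc(C=O)c(O)cc1O[Si](C(C)C)(C(C)C)C(C)C | intermediate (not isolated)
5 | 5-acetyl-2-hydroxy-4-[(triisopropylsilyl)oxy]benzaldehyde | CC(=O)c1cc(C=O)c(O)cc1O[Si](C(C)C)(C(C)C)C(C)C | intermediate
6 | 3-chloro-2-(chloromethyl)prop-1-ene | C=C(CCl)CCl | starting material
7 | 5-acetyl-2-{[2-(chloromethyl)prop-2-en-1-yl]oxy}-4-[(triisopropylsilyl)oxy]benzaldehyde | CC(=O)c1cc(C=O)c(OCC(=C)CCl)cc1O[Si](C(C)C)(C(C)C)C(C)C | intermediate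
8 | 1-[4-{[2-(chloromethyl)prop-2-en-1-yl]oxy}-5-(hydroxymethyl)-2-[(triisopropylsilyl)oxy]phenyl]ethan-1-one | CC(=O)c1cc(CO)c(OCC(=C)CCl)cc1O[Si](C(C)C)(C(C)C)C(C)C | intermediate
9 | bis(pinacolato)diboron | CC1(C)OB(B2OC(C)(C)C(C)(C)O2)OC1(C)C | starting material
10 | 1-[5-(hydroxymethyl)-4-({2-[(4,4,5,5-tetramethyl-1,3,2-dioxaborolan-2-yl)methyl]prop-2-en-1-yl}oxy)-2-[(triisopropylsilyl)oxy]phenyl]ethan-1-one | CC(=O)c1cc(CO)c(OCC(=C)CB2OC(C)(C)C(C)(C)O2)cc1O[Si](C(C)C)(C(C)C)C(C)C | intermediate
11 | 1-[5-(hydroxymethyl)-4-{[(1Z)-2-methyl-3-(4,4,5,5-tetramethyl-1,3,2-dioxaborolan-2-yl)prop-1-en-1-yl]oxy}-2-[(triisopropylsilyl)oxy]phenyl]ethan-1-one | CC(=O)c1cc(CO)c(O/C=C(/C)CB2OC(C)(C)C(C)(C)O2)cc1O[Si](C(C)C)(C(C)C)C(C)C | intermediate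
12 | 5-acetyl-2-{[(1Z)-2-methyl-3-(4,4,5,5-tetramethyl-1,3,2-dioxaborolan-2-yl)prop-1-en-1-yl]oxy}-4-[(triisopropylsilyl)oxy]benzaldehyde | CC(=O)c1cc(C=O)c(O/C=C(/C)CB2OC(C)(C)C(C)(C)O2)cc1O[Si](C(C)C)(C(C)C)C(C)C | intermediate
13 | 1-[(2S,3S)-2-(prop-1-en-2-yl)-3-[(4,4,5,5-tetramethyl-1,3,2-dioxaborolan-2-yl)oxy]-6-[(triisopropylsilyl)oxy]-2,3-dihydro-1-benzofuran-5-yl]ethan-1-one | C=C(C)[C@@H]1Oc2cc(O[Si](C(C)C)(C(C)C)C(C)C)c(C(C)=O)cc2[C@@H]1OB3OC(C)(C)C(C)(C)O3 | intermediate (not isolated)
14 | 1-[(2S,3S)-3-hydroxy-2-(prop-1-en-2-yl)-6-[(triisopropylsilyl)oxy]-2,3-dihydro-1-benzofuran-5-yl]ethan-1-one | C=C(C)[C@@H]1Oc2cc(O[Si](C(C)C)(C(C)C)C(C)C)c(C(C)=O)cc2[C@@H]1O | intermediate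
15 | (E)-but-2-enal | C/C=C/C=O | starting material
16 | (Z)-2-iodobut-2-enal | C/C=C(\I)C=O | intermediate
17 | (Z)-2-iodobut-2-en-1-ol | C/C=C(\I)CO | intermediate
18 | lithium (E)-2-lithiobut-2-en-1-olate (lithium cis to methyl; the descriptor changes only through CIP priority) | C/C=C(\[Li])CO[Li] | intermediate (not isolated)
19 | (Z)-2-(hydroxymethyl)but-2-enoic acid | C/C=C(\C(=O)O)CO | intermediate
20 | acetic (Z)-2-(acetoxymethyl)but-2-enoic anhydride | C/C=C(\C(=O)OC(C)=O)COC(C)=O | intermediate (not isolated)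
21 | (Z)-2-(acetoxymethyl)but-2-enoic acid | C/C=C(\C(=O)O)COC(C)=O | intermediate
22 | (Z)-2-(acetoxymethyl)but-2-enoyl chloride | C/C=C(\C(Cl)=O)COC(C)=O | intermediate (not isolated)
23 | (2S,3S)-5-acetyl-2-(prop-1-en-2-yl)-6-[(triisopropylsilyl)oxy]-2,3-dihydro-1-benzofuran-3-yl (2Z)-2-(acetoxymethyl)but-2-enoate | C=C(C)[C@@H]1Oc2cc(O[Si](C(C)C)(C(C)C)C(C)C)c(C(C)=O)cc2[C@@H]1OC(=O)/C(=C\C)COC(C)=O | intermediate
24 | (2S,3S)-5-acetyl-6-hydroxy-2-(prop-1-en-2-yl)-2,3-dihydro-1-benzofuran-3-yl (2Z)-2-(acetoxymethyl)but-2-enoate | C=C(C)[C@@H]1Oc2cc(O)c(C(C)=O)cc2[C@@H]1OC(=O)/C(=C\C)COC(C)=O | target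

Total steps: 14. Longest linear sequence: 10 steps (steps 1–8, 13 and 14); the side-chain acid takes steps 9–12.

**Steps most likely to fail**

Step 8. The uncatalysed ring closure may compete during oxidation, handling or the reaction itself and erode the enantiomeric purity, or the tether may weaken the facial discrimination by the acid. The fallback uses known chemistry and sets out from 12. Closure without catalyst in toluene at 40 °C should give the racemic cis borate, that is 13 together with its enantiomer, 1-[(2R,3R)-2-(prop-1-en-2-yl)-3-(pinacolboryloxy)-6-(triisopropylsilyloxy)-2,3-dihydro-1-benzofuran-5-yl]ethan-1-one F1. Aqueous work-up then gives 14 and its enantiomer, the (2R,3R) alcohol F2. Acylative kinetic resolution follows, with benzotetramisole (the enantiomer that acylates the 3R alcohol, fixed on the racemate), propanoic anhydride and i-Pr2NEt in CHCl3 at 0 °C. It should convert F2 into the (2R,3R) propanoate F3 and leave 14, which is separated by chromatography and re-enters the route at step 13.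

Step 6. Turnover on the 1,1-disubstituted alkene may be slow, the hydrogen shift may run toward boron to give a vinylboronate, the 2-substituent may lower the syn preference and give E/Z mixtures, or the benzylic hydroxyl may add to the new enol ether. The fallback takes the geometry from a vinyl iodide instead and sets out from 5. Copper-catalysed O-vinylation (CuI, N,N-dimethylglycine, Cs2CO3, dioxane, 80 °C) with the known, geometrically pure (Z)-3-iodo-2-methylprop-2-en-1-ol should give, with retention, 5-acetyl-2-{[(1Z)-3-hydroxy-2-methylprop-1-en-1-yl]oxy}-4-[(triisopropylsilyl)oxy]benzaldehyde F4. Borohydride reduction as in step 4 gives 1-[5-(hydroxymethyl)-4-{[(1Z)-3-hydroxy-2-methylprop-1-en-1-yl]oxy}-2-[(triisopropylsilyl)oxy]phenyl]ethan-1-one F5. Palladium-catalysed borylation of the allylic (not the benzylic) alcohol with bis(pinacolato)diboron then gives 11, and the route continues at step 7.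

Step 13. Acylation of the hindered cis alcohol may stall, the acid chloride may form a ketene and lose its Z geometry, or the amide base may enolise the methyl ketone. The fallback sets out from 19 and 14 and replaces the acetate by a silyl ether, which cannot leave in an SN2′ process, so that nucleophilic catalysis becomes usable. Silylation of 19 (TBSCl, imidazole, DMF) gives tert-butyldimethylsilyl (2Z)-2-{[(tert-butyldimethylsilyl)oxy]methyl}but-2-enoate F6. K2CO3 in aqueous methanol cleaves only the silyl ester and gives (2Z)-2-{[(tert-butyldimethylsilyl)oxy]methyl}but-2-enoic acid F7. Steglich esterification with 14 (EDC·HCl, DMAP, CH2Cl2, 0 °C) gives the (2S,3S) silyl-ether ester F8. HF·pyridine in THF removes both silyl groups to give (2S,3S)-5-acetyl-6-hydroxy-2-(prop-1-en-2-yl)-2,3-dihydro-1-benzofuran-3-yl (2Z)-2-(hydroxymethyl)but-2-enoate F9. Acetylation of the primary allylic hydroxyl beside the chelated phenol (Ac2O, 2,4,6-collidine, CH2Cl2, −20 °C) then gives 24 directly.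

**Further compounds**
F1 | step 8 | 1-[(2R,3R)-2-(prop-1-en-2-yl)-3-[(4,4,5,5-tetramethyl-1,3,2-dioxaborolan-2-yl)oxy]-6-[(triisopropylsilyl)oxy]-2,3-dihydro-1-benzofuran-5-yl]ethan-1-one | C=C(C)[C@H]1Oc2cc(O[Si](C(C)C)(C(C)C)C(C)C)c(C(C)=O)cc2[C@H]1OB3OC(C)(C)C(C)(C)O3
F2 | step 8 | 1-[(2R,3R)-3-hydroxy-2-(prop-1-en-2-yl)-6-[(triisopropylsilyl)oxy]-2,3-dihydro-1-benzofuran-5-yl]ethan-1-one | C=C(C)[C@H]1Oc2cc(O[Si](C(C)C)(C(C)C)C(C)C)c(C(C)=O)cc2[C@H]1O
F3 | step 8 | (2R,3R)-5-acetyl-2-(prop-1-en-2-yl)-6-[(triisopropylsilyl)oxy]-2,3-dihydro-1-benzofuran-3-yl propanoate | C=C(C)[C@H]1Oc2cc(O[Si](C(C)C)(C(C)C)C(C)C)c(C(C)=O)cc2[C@H]1OC(=O)CC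
F4 | step 6 | 5-acetyl-2-{[(1Z)-3-hydroxy-2-methylprop-1-en-1-yl]oxy}-4-[(triisopropylsilyl)oxy]benzaldehyde | CC(=O)c1cc(C=O)c(O/C=C(/C)CO)cc1O[Si](C(C)C)(C(C)C)C(C)C
F5 | step 6 | 1-[5-(hydroxymethyl)-4-{[(1Z)-3-hydroxy-2-methylprop-1-en-1-yl]oxy}-2-[(triisopropylsilyl)oxy]phenyl]ethan-1-one | CC(=O)c1cc(CO)c(O/C=C(/C)CO)cc1O[Si](C(C)C)(C(C)C)C(C)C
F6 | step 13 | tert-butyldimethylsilyl (2Z)-2-{[(tert-butyldimethylsilyl)oxy]methyl}but-2-enoate | C/C=C(\C(=O)O[Si](C)(C)C(C)(C)C)CO[Si](C)(C)C(C)(C)C
F7 | step 13 | (2Z)-2-{[(tert-butyldimethylsilyl)oxy]methyl}but-2-enoic acid | C/C=C(\C(=O)O)CO[Si](C)(C)C(C)(C)C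
F8 | step 13 | (2S,3S)-5-acetyl-2-(prop-1-en-2-yl)-6-[(triisopropylsilyl)oxy]-2,3-dihydro-1-benzofuran-3-yl (2Z)-2-{[(tert-butyldimethylsilyl)oxy]methyl}but-2-enoate | C=C(C)[C@@H]1Oc2cc(O[Si](C(C)C)(C(C)C)C(C)C)c(C(C)=O)cc2[C@@H]1OC(=O)/C(=C\C)CO[Si](C)(C)C(C)(C)C
F9 | step 13 | (2S,3S)-5-acetyl-6-hydroxy-2-(prop-1-en-2-yl)-2,3-dihydro-1-benzofuran-3-yl (2Z)-2-(hydroxymethyl)but-2-enoate | C=C(C)[C@@H]1Oc2cc(O)c(C(C)=O)cc2[C@@H]1OC(=O)/C(=C\C)CO
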